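The reagent looked to be paid twice in the earlier runs: once to open the starting material, once to turn open intermediate into product.

| flask | starting material | partner | reagent | remark | time |
|---|---|---|---|---|---|
| winter | 20 mM | 2 equiv | 1.1 equiv | run made earlier |  |
| autumn | 29 mM | 2 equiv | 1.1 equiv | run made earlier |  |
| noon | 39 mM | 2 equiv | 2.2 equiv | run made earlier |  |
| flask | 39 mM | 2.00 equiv | 1.10 equiv |  | 2.5 h |

| run | time / min | open intermediate / % | product / % |
|---|---|---|---|
| winter | 1.33 | 67.7 | 0 |
| winter | 3.00 | 81.9 | 0.3 |
| winter | 8.00 | 90.2 | 2.8 |
| winter | 20.0 | 89.6 | 6.1 |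
| winter | 50.0 | 84.3 | 11.4 |
| winter | 120 | 82.1 | 13.4 |
| autumn | 1.33 | 74.6 | 0.2 |
| autumn | 3.00 | 86.1 | 0.4 |
| autumn | 8.00 | 90.1 | 4.1 |
| autumn | 20.0 | 87.4 | 8.3 |
| autumn | 50.0 | 83.3 | 12.8 |
| autumn | 120 | 82.1 | 13.7 |
| noon | 1.33 | 97.5 | 0.9 |
| noon | 4.00 | 92.3 | 7.3 |
| noon | 12.0 | 66.7 | 32.6 |
| noon | 40.0 | 22.6 | 77.1 |
| noon | 120 | 2.6 | 97.2 |

(readings scatter by 0.3 percentage points)

- what was read earlier has a scatter of 0.3 percentage points, one standard deviation

- time up to 2.5 h at which open intermediate stands highest
- the amount of open intermediate, in percent of the starting material charged, at that time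
- the first time at which open intermediate reaches 63%, in the same percent, in min

At the last autumn reading I reckoned

c(open intermediate) + 2 c(product) = 82.1% + 2 × 13.7% = 110%

I called this sum, in percent of the starting material charged, the reagent bill. It stood close to the charge of 1.1 equiv, so the reagent looked like the limiting reagent.

The flask has that same charge, 1.10 equiv, and two extremes can be solved in the head. In one, opening ended before product began: the surplus 10.0% bought that much product, leaving 90.0% open intermediate. In the other, each open intermediate went on at once: the bill gave 55.0% product and no open intermediate. The winter run lay nearer the first, with 67.7% open intermediate against 0% product at 1.33 min, so I expected a peak near its reading of 90.2%.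

Taking each step as bimolecular, I shrank times by the concentration ratio:

peak: 8.00 min → 4.10 min (winter), 5.95 min (autumn)

winter's first reading: 1.33 min → 0.682 min

The asked level lies below that first reading, so I placed it a little earlier.

The forecast gave 0.08 h, 90.3% and 0.55 min, holding that “the time scale shrinks roughly as” the inverse of the concentration.

The flask gave 5.70 min, 90.5% and 0.560 min.

    reagent + partner → second intermediate (k = 1.50 /M/min)
    starting material + reagent → open intermediate (k = 69.0 /M/min)
    open intermediate + second intermediate → product (k = 2.40 /M/min)

At 2.50 h the flask held 82.5% open intermediate, 13.8% product and 0% reagent, with the second intermediate down to 5.84 × 10⁻⁵ mM, so its bill closed at 110%, level with the 110% read in the autumn run. In the same flask run without the consumption of reagent, the peak stood at 97.9% instead of 90.5%, so that consumption held it down by 7.3 percentage points. A neighbouring flask with 0.800 equiv of partner ended with 0% reagent and the second intermediate at 0.00214 mM, and its 89.6% open intermediate and 10.2% product paid a bill of 110%.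

All runs are calculated for an exercise, noise included.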